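Delta and beta carry the same 2 mol% of precatalyst, but delta stays at 90 °C for 25 h, longer than the 4.0 h beta spends there before cooling to 60 °C.

| setting | north | south-east | west | delta | beta |
|---|---|---|---|---|---|
| substrate | 10 mM | 13 mM | 15 mM | 10 mM | 20 mM |
| precatalyst | 2 mol% | 2 mol% | 2 mol% | 2 mol% | 2 mol% |
| temperature | 55 °C | 75 °C | 55 °C |  |  |
| remark | run made earlier | run made earlier | run made earlier | at 90 °C throughout | at 90 °C until 4.0 h, from then on at 60 °C |
| time |  |  |  | 25 h | 8.0 h |

- the winner by amount of product, in percent of the substrate charged; "neither" if no more than 2 percentage points parts them (delta / beta / neither)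
- how much product is there at the end, in percent of the substrate charged: delta
- how much product is there at the end, in percent of the substrate charged: beta

- the earlier runs were read with a standard deviation of 2 percentage points
- candidate steps: substrate + free catalyst -> catalyst intermediate A; catalyst intermediate A <-> catalyst intermediate B; catalyst intermediate B <-> free catalyst + product; precatalyst -> free catalyst
- where the amount of substrate changes, what is given in equivalents or mol% on it follows

I reckoned in fractions of the charge. At this loading, converting the charge takes 50.0 turns of each catalyst charged: the turnover number needed, one over the loading.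

- north (time / h: product / %, substrate / %): 2.50: 1, 102; 5.00: 0, 98; 8.00: 6, 101; 15.0: 3, 96; 30.0: 2, 95
- south-east (time / h: product / %, substrate / %): 0.833: 1, 99; 2.00: 0, 99; 3.00: 1, 94; 6.00: 8, 94; 12.0: 21, 78
- west (time / h: product / %, substrate / %): 2.50: 0, 101; 5.00: 0, 101; 8.00: 2, 98; 15.0: 0, 100; 30.0: 3, 99

(readings scatter by 2 percentage points)

I read the south-east table downward. At 0.833 h, 2.00 h and 3.00 h the product stood at 1 %, 0 % and 1 %, inside the scatter of 2 percentage points, so I read a lag. Then came 8 % at 6.00 h and 21 % at 12.0 h, so between those rows the catalyst charged turned, on average, at a read rate of 1.08 h⁻¹. The north and west tables end at 2 % and 3 %, near the scatter, and I drew no temperature law from them.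

So I asked what factor over that rate each flask requires. I assumed the rate ignores the substrate charge and set aside the lag and the cool hours. Delta then requires 1.85, but beta, to finish in its hot hours, requires 11.5, a larger factor. I committed to delta as the winner, nearly complete, with beta unfinished.

The forecast gave delta, with 92 % for delta and 34 % for beta: “Extrapolating to 90 °C gives about 4× the 75 °C values”. Its factor of 4 lies between my two .

Delta gave 97.8 %, 5.8 points above the forecast, and beta gave 30.5 %, so the winner was delta.

    substrate + free catalyst → catalyst intermediate A (k = 0.856 M⁻¹ s⁻¹, Ea = 69.0 kJ mol⁻¹)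
    catalyst intermediate A ⇌ catalyst intermediate B (K = 0.310, k = 0.0157 s⁻¹, Ea = 107 kJ mol⁻¹, ΔH = −87.0 kJ mol⁻¹)
    catalyst intermediate B ⇌ free catalyst + product (K = 0.0266 M, k = 0.0140 s⁻¹, Ea = 112 kJ mol⁻¹, ΔH = −30.0 kJ mol⁻¹)
    precatalyst → free catalyst (k = 8.64 × 10⁻⁵ s⁻¹, Ea = 113 kJ mol⁻¹)
    (constants at 90 °C)

In beta at 8.00 h, 27.6 % of the catalyst charged was still precatalyst. Beta's product came to 15.2 turns of the 50.0 needed. A neighbour flask, like beta but with 0.8 mol% of precatalyst, gave 12.9 %, which is 16.1 turns of the 125 it needed.

(Readings and results are simulated from invented constants; scatter was added.)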